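Assumption: enol ester 8 is drawn as one tautomer although it equilibrates with its mirror-image enol and the diketone. Diene 9 is racemic, and its single stereocentre is erased in step 7. Compounds 1 and 6 are taken to be purchasable.

## The problem

Merochlorophaeic acid (14) is a meta-depside. Its two benzene rings are joined only by an ester between the carboxyl of ring A (2,4-dimethoxy-6-propylbenzoyl) and the C3 oxygen of ring B (C1 CO2H, C2 OH, C3 O-acyl, C4 OH, C5 H, C6 pentyl). The molecule has no stereocentre, so the difficulty is regiochemical and steric. The acyl carbon of ring A lies between a methoxy and a propyl group, and its partner oxygen is the middle one of a 1,2,3-trioxygenated arene. A conventional esterification would have to bring a shielded acyl donor to that middle oxygen after the two outer hydroxyls had been told apart and protected. The groups that will not survive rough treatment are: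
- the aryl ester, which hydroxide or alkoxide cleaves and which can migrate to a neighbouring phenol oxygen;
- the 2,4-dihydroxybenzoic acid, which decarboxylates on heating or in strong acid;
- the free, electron-rich phenols, which are open to oxidation and halogenation;
- the methoxy group ortho to the ester carbonyl, which Lewis acids can demethylate.

The enabling feature is that C3 of ring B, with its ester oxygen between the hydroxyl-bearing C2 and C4, corresponds to C2 of a cyclohexane-1,3-dione. That carbon can be made electrophilic as a diazo carbon, so the C3–O bond can be formed with the carboxyl oxygen as nucleophile, away from the shielded acyl carbon. Without its carboxyl, ring B is also mirror-symmetric about the C3–C6 axis, so C1 and C5 are equivalent and the carboxyl carbon can be introduced last.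

## Retrosynthesis

**C1–carboxyl bond (14 to 13 to 11).** The first cut is the bond between C1 of ring B and the carboxyl carbon. Acid 14 is taken back to aldehyde 13, and 13 (through the α-chloro ether 12) to the symmetric resorcinol ester 11. Carrying the carboxyl through as an ester would make the dione partner unsymmetrical and would require an ester cleavage next to the depside ester at the end. In 11 the two open ring B positions are equivalent, and each is ortho to one hydroxyl and para to the other. The forward steps must formylate ring B once, leave ring A alone, and oxidise the aldehyde without chlorinating the ring.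

**Aromaticity of ring B (11 to 10 to 9 to 8).** No skeletal bond is cut here; ring B is taken back two oxidation levels. Phenol 11 comes from its bis-silyl ether 10, 10 from the bis-silyl dienol ether 9, and 9 from the 2-aroyloxy-1,3-dione enol 8. The alternative is to keep ring B aromatic and acylate a triol, which raises the protection and hindrance problems described above. In 8 the two flanking oxygens are carbonyl or enol oxygens, so no protecting group is needed when the ester bond is made. The forward sequence must dehydrogenate the ring without touching the aryl ester or ring A.

**Ring B C3–O bond (8 to 7 and 5).** The key cut is the bond between the dione C2 (ring B C3) and the ester oxygen. It gives the diazo dione 7 and the ring A acid 5. Cutting the acyl C–O bond instead would require nucleophilic attack at a di-ortho-substituted acyl carbon. With the chosen cut the hindered acid acts through its unhindered oxygen, and the hindrance then protects the product against acyl migration. The precursors are a symmetric, achiral diazo dione and a simple benzoic acid. The forward reaction must favour O–H insertion over the other reactions open to the carbenoid.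

**Diazo group (7 to 6).** The C=N2 bond of 7 is traced to the active methylene of the purchasable dione 6 by diazo transfer. No other position of 6 lies between two carbonyl groups, so the site is unambiguous.

**Ring A carboxyl (5 to 4 to 2 to 1).** The bond between C1' and the carboxyl carbon is cut: acid 5 comes from aldehyde 4, and 4 (through the iminium salt 3) from the dimethyl ether 2 by formylation. The two O–methyl bonds of 2 lead back to divarinol (1). Lithiation and carboxylation of 2 would go between the two methoxy groups and give the wrong isomer. Electrophilic formylation prefers the position para to one methoxy and ortho to the other, which is the one required.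

## Roads not taken

**Alternative 1: biomimetic aldol closure of ring A on the depside ester.**
- Cut: the C1'–C6' bond of ring A, which unfolds ring A into a 3,5,7-trioxodecanoyl chain. The chain is carried as the ester A2 of the protected ring B phenol A3, benzyl 2,4-bis(benzyloxy)-3-hydroxy-6-pentylbenzoate.
- Key step: triethylamine and then trifluoroacetic acid should make chain C2 add to the C7 ketone. Loss of water then gives the 2',4'-dihydroxy-6'-propylbenzoate A1.
- Merits: the ester bond is made with an unhindered aliphatic acyl donor, so the steric problem disappears. The ring B carboxyl is present from the start, so no late electrophilic substitution is needed on a molecule with two electron-rich rings.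
- Weak points: the aryl ester in A2 is an activated ester. Closure of an enol oxygen onto it (to a 4-hydroxy-2-pyrone) or a Claisen closure from C6 would expel the ring B phenoxide and destroy the depside bond. A1 then needs both ring A hydroxyls methylated, one of them hydrogen-bonded to the ester carbonyl, followed by removal of three benzyl groups. A3 is a differentially protected 2,3,4-trioxygenated benzoate that needs its own multistep synthesis.
- Comparison: this road is longer and carries more protecting groups. It is better in avoiding a late ring-selective formylation. The chosen plan relies instead on the symmetry of 11 and on phenoxide direction of the electrophile to ring B.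

**Alternative 2: late desymmetrising formylation as the key step.**
- Cut: the C1–formyl bond of the aldehyde A4, which has the same structure as 13. Its precursor is the symmetric depside A5, which has the same structure as 11.
- Key step: dichloromethyl methyl ether and TiCl4 formylate A5 at the carbon ortho to one hydroxyl and para to the other.
- This road differs from the chosen plan only in how A5 is made. It would come from esterification of acid 5 with the middle oxygen of 5-pentylbenzene-1,2,3-triol A6, or a bis-protected form of it.
- Merits: the end game is identical to the chosen one. Mixed-anhydride esterification of electron-rich, di-ortho-substituted benzoic acids is better precedented than carbenoid insertion into a carboxylic acid O–H bond of this kind. On that point this road is the safer one.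
- Weak points: A6 is not a catalogue compound and is air-sensitive. Selective acylation of its middle oxygen is not secure, because the outer hydroxyls are less hindered. Protecting the outer hydroxyls adds steps and a further selectivity problem.
- Comparison: the step count could be similar. The chosen plan avoids making and handling a pyrogallol and needs no hydroxyl differentiation, because the flanking oxygens are carbonyl oxygens when the C–O bond forms. It also starts from an inexpensive symmetric dione. Its cost is a less proven key step.

**Alternative 3: ring A by Diels–Alder benzannulation of an ynoate ester.**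
- Cut: the C1'–C2' and C5'–C6' bonds of ring A. The hex-2-ynoate A8 of phenol A3 would react with 1,1-dimethoxy-3-(trimethylsilyloxy)buta-1,3-diene A9.
- Key step: thermal [4+2] cycloaddition, then loss of methanol and of the silyl group, should give the 4'-hydroxy-2'-methoxy-6'-propylbenzoate A7.
- Merits: the acylation partner is an unhindered ynoic acid. The substitution pattern of ring A is fixed by the polarisation of diene and dienophile. This is more rigorous than the regioselectivity of an electrophilic formylation.
- Weak points: A3 is needed again. A β-alkyl ynoate is a sluggish dienophile, so heating is required in the presence of a moisture-sensitive ketene acetal and an aryl ester. A7 still needs O-methylation at C4' and three debenzylations. The cycloaddition builds an arene whose pattern is purchasable as divarinol.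
- Comparison: regiocontrol in ring A is better here. The chosen plan relies on the known para preference of the Vilsmeier–Haack reaction on 2 and on removing any isomer at the stage of a small aldehyde. It is clearly shorter.

Key step: step 5

## Route

Step 1
Reactants: 1 divarinol (5-propylbenzene-1,3-diol)
Product: 2 1,3-dimethoxy-5-propylbenzene
Conditions: MeI, K2CO3, acetone, reflux
Reagents that add atoms: iodomethane, CI
Why: Williamson ether synthesis; both phenoxides are unhindered, and O-alkylation of a resorcinol with a methyl halide and carbonate is routine.

Step 2
Reactants: 2 1,3-dimethoxy-5-propylbenzene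
Product: 4 2,4-dimethoxy-6-propylbenzaldehyde, via iminium chloride 3 (not isolated)
Conditions: POCl3, DMF, 0 °C to 70 °C; then aq NaOAc
Reagents that add atoms: N,N-dimethylformamide, CN(C)C=O; water, O
Why: Vilsmeier–Haack formylation; the chloroiminium ion should attack para to one methoxy and ortho to the other (two equivalent sites) rather than the more crowded site between the methoxy groups, and hydrolysis of iminium salt 3 releases the aldehyde.

Step 3
Reactants: 4 2,4-dimethoxy-6-propylbenzaldehyde
Product: 5 2,4-dimethoxy-6-propylbenzoic acid
Conditions: NaClO2, NaH2PO4, 2-methyl-2-butene, t-BuOH/H2O, rt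
Reagents that add atoms: sodium chlorite NaClO2, [Na+].[O-]Cl=O
Why: Pinnick oxidation; chlorous acid oxidises the hindered aldehyde without needing attack by a bulky reagent, and the alkene removes hypochlorous acid before it can chlorinate the dimethoxy ring.

Step 4
Reactants: 6 5-pentylcyclohexane-1,3-dione
Product: 7 2-diazo-5-pentylcyclohexane-1,3-dione
Conditions: 4-acetamidobenzenesulfonyl azide, Et3N, MeCN, 0 °C to rt
Reagents that add atoms: 4-acetamidobenzenesulfonyl azide, CC(=O)Nc1ccc(cc1)S(=O)(=O)N=[N+]=[N-]
Why: Regitz diazo transfer; the only doubly activated methylene of the dione attacks the sulfonyl azide and loses the sulfonamide, a standard reaction of cyclic 1,3-diones.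

Step 5
Reactants: 7 2-diazo-5-pentylcyclohexane-1,3-dione; 5 2,4-dimethoxy-6-propylbenzoic acid
Product: 8 2-hydroxy-6-oxo-4-pentylcyclohex-1-en-1-yl 2,4-dimethoxy-6-propylbenzoate
Conditions: Rh2(OAc)4 (2 mol %), 5 (1.5 equiv), 4 Å MS, ClCH2CH2Cl, 60 °C, slow addition of 7
Reagents that add atoms: none
Why: Rh2(OAc)4, a divalent rhodium carboxylate, should take nitrogen from 7 and give an electrophilic acceptor/acceptor carbenoid at the dione C2. The carboxyl oxygen of 5 adds to this carbon, and a proton shift completes the O–H insertion, forming the bond that becomes the ring B C3–O ester bond; the product settles as the enol 8. The closest known reaction type is the Rh2(OAc)4-catalysed O–H insertion of 2-diazo-1,3-dicarbonyl compounds into carboxylic acids. No ring closes and no configuration is set, since the pentyl-bearing carbon of 8 is stereogenic only within one enol tautomer and the two enols interconvert. The step needs O–H insertion to win over Wolff ring contraction, over carbenoid attack on ring A, and over a second insertion into the enol O–H of 8. Slow addition of 7 to an excess of the acid at moderate temperature keeps a fast O–H trap available to each carbenoid. Ring A of 5 is deactivated by its carboxyl, and the enol O–H of 8 is crowded and hydrogen-bonded to the ester carbonyl. The ortho methoxy and propyl groups do not hinder the reacting oxygen, and they should suppress acyl migration in 8.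

Step 6
Reactants: 8 2-hydroxy-6-oxo-4-pentylcyclohex-1-en-1-yl 2,4-dimethoxy-6-propylbenzoate
Product: 9 2,6-bis[(tert-butyldimethylsilyl)oxy]-4-pentylcyclohexa-1,5-dien-1-yl 2,4-dimethoxy-6-propylbenzoate (racemic)
Conditions: TBSOTf (2.5 equiv), Et3N, CH2Cl2, 0 °C to rt
Reagents that add atoms: tert-butyldimethylsilyl trifluoromethanesulfonate, CC(C)(C)[Si](C)(C)OS(=O)(=O)C(F)(F)F
Why: Soft enolisation of a 1,3-dione with a silyl triflate and amine; silylation of the enol and then of the vinylogous ester carbonyl gives a symmetric 1,3-bis(silyloxy)allyl cation, and loss of a proton from either flanking CH2 gives the same racemic diene.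

Step 7
Reactants: 9 2,6-bis[(tert-butyldimethylsilyl)oxy]-4-pentylcyclohexa-1,5-dien-1-yl 2,4-dimethoxy-6-propylbenzoate
Product: 10 2,6-bis[(tert-butyldimethylsilyl)oxy]-4-pentylphenyl 2,4-dimethoxy-6-propylbenzoate
Conditions: DDQ, 2,4,6-collidine, PhMe, 0 °C to rt
Reagents that add atoms: none
Why: DDQ dehydrogenation of a silyloxy cyclohexadiene; hydride loss from the pentyl-bearing carbon gives a cation stabilised by both silyloxy groups, and loss of the adjacent proton aromatises ring B; any partly desilylated phenol converges on 11 in step 8.

Step 8
Reactants: 10 2,6-bis[(tert-butyldimethylsilyl)oxy]-4-pentylphenyl 2,4-dimethoxy-6-propylbenzoate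
Product: 11 2,6-dihydroxy-4-pentylphenyl 2,4-dimethoxy-6-propylbenzoate
Conditions: TBAF, AcOH, THF, 0 °C
Reagents that add atoms: none
Why: Fluoride cleavage of aryl silyl ethers; the acetic acid buffer protonates each phenoxide as it forms, so the hindered aryl ester should neither cleave nor migrate.

Step 9
Reactants: 11 2,6-dihydroxy-4-pentylphenyl 2,4-dimethoxy-6-propylbenzoate
Product: 13 3-formyl-2,6-dihydroxy-4-pentylphenyl 2,4-dimethoxy-6-propylbenzoate, via chloro(methoxy)methyl arene 12 (not isolated)
Conditions: Cl2CHOMe, TiCl4, CH2Cl2, −20 °C to 0 °C; then ice-cold aq HCl
Reagents that add atoms: dichloromethyl methyl ether, COC(Cl)Cl; water, O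
Why: Rieche formylation of a phenol; the titanium phenoxide directs the chloro(methoxy)carbenium ion to the ring B carbon ortho to one oxygen and para to the other (two equivalent sites), ring A is deactivated by its TiCl4-bound ester carbonyl, and the first formyl group deactivates ring B against a second attack.

Step 10
Reactants: 13 3-formyl-2,6-dihydroxy-4-pentylphenyl 2,4-dimethoxy-6-propylbenzoate
Product: 14 merochlorophaeic acid (2,4-dihydroxy-3-[(2,4-dimethoxy-6-propylbenzoyl)oxy]-6-pentylbenzoic acid)
Conditions: NaClO2, NaH2PO4, 2-methyl-2-butene (large excess), t-BuOH/THF/H2O, 0 °C to rt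
Reagents that add atoms: sodium chlorite NaClO2, [Na+].[O-]Cl=O
Why: Pinnick oxidation of an ortho-hydroxybenzaldehyde; the buffered, mildly acidic medium should spare the aryl ester and the acid product, and the alkene scavenger protects the free ring B position from chlorination.

## Compound list

1 | divarinol (5-propylbenzene-1,3-diol) | CCCc1cc(O)cc(O)c1 | starting material
2 | 1,3-dimethoxy-5-propylbenzene | CCCc1cc(OC)cc(OC)c1 | intermediate
3 | N-[(2,4-dimethoxy-6-propylphenyl)methylidene]-N-methylmethanaminium chloride (formed in the flask, not isolated) | CCCc1cc(OC)cc(OC)c1C=[N+](C)C.[Cl-] | intermediate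
4 | 2,4-dimethoxy-6-propylbenzaldehyde | CCCc1cc(OC)cc(OC)c1C=O | intermediate
5 | 2,4-dimethoxy-6-propylbenzoic acid | CCCc1cc(OC)cc(OC)c1C(=O)O | intermediate
6 | 5-pentylcyclohexane-1,3-dione | CCCCCC1CC(=O)CC(=O)C1 | starting material
7 | 2-diazo-5-pentylcyclohexane-1,3-dione | CCCCCC1CC(=O)C(=[N+]=[N-])C(=O)C1 | intermediate
8 | 2-hydroxy-6-oxo-4-pentylcyclohex-1-en-1-yl 2,4-dimethoxy-6-propylbenzoate (interconverting enols, no fixed configuration) | CCCCCC1CC(O)=C(OC(=O)c2c(CCC)cc(OC)cc2OC)C(=O)C1 | intermediate
9 | 2,6-bis[(tert-butyldimethylsilyl)oxy]-4-pentylcyclohexa-1,5-dien-1-yl 2,4-dimethoxy-6-propylbenzoate (racemic) | CCCCCC1CC(O[Si](C)(C)C(C)(C)C)=C(OC(=O)c2c(CCC)cc(OC)cc2OC)C(O[Si](C)(C)C(C)(C)C)=C1 | intermediate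
10 | 2,6-bis[(tert-butyldimethylsilyl)oxy]-4-pentylphenyl 2,4-dimethoxy-6-propylbenzoate | CCCCCc1cc(O[Si](C)(C)C(C)(C)C)c(OC(=O)c2c(CCC)cc(OC)cc2OC)c(O[Si](C)(C)C(C)(C)C)c1 | intermediate
11 | 2,6-dihydroxy-4-pentylphenyl 2,4-dimethoxy-6-propylbenzoate | CCCCCc1cc(O)c(OC(=O)c2c(CCC)cc(OC)cc2OC)c(O)c1 | intermediate
12 | 3-[chloro(methoxy)methyl]-2,6-dihydroxy-4-pentylphenyl 2,4-dimethoxy-6-propylbenzoate (racemic, titanium-bound in the flask, not isolated) | CCCCCc1cc(O)c(OC(=O)c2c(CCC)cc(OC)cc2OC)c(O)c1C(Cl)OC | intermediate
13 | 3-formyl-2,6-dihydroxy-4-pentylphenyl 2,4-dimethoxy-6-propylbenzoate | CCCCCc1cc(O)c(OC(=O)c2c(CCC)cc(OC)cc2OC)c(O)c1C=O | intermediate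
14 | merochlorophaeic acid (2,4-dihydroxy-3-[(2,4-dimethoxy-6-propylbenzoyl)oxy]-6-pentylbenzoic acid) | CCCCCc1cc(O)c(OC(=O)c2c(CCC)cc(OC)cc2OC)c(O)c1C(=O)O | target

## Step count and risks

Total: 10 steps. Longest linear sequence: 9 steps (steps 1, 2, 3, 5, 6, 7, 8, 9, 10, from divarinol 1). The dione branch joins after one step (step 4).

**Step 5 (key step).**
- What may go wrong: Wolff ring contraction of the diazo dione or carbenoid to a ketene; carbenoid attack on the dimethoxy ring of 5 or of 8; a second insertion into the enol O–H of 8; slow exchange of the hindered acid into the catalyst, which would lower turnover.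
- Fallback: a carbene-free route to the same bond. It sets out from 6: PhI(OAc)2 and KOH in methanol should give phenyliodonium 2,6-dioxo-4-pentylcyclohexan-1-ide F1. With acid 5 in CH2Cl2 or MeCN (catalytic Cu(acac)2 if needed), F1 is protonated at carbon and the carboxylate displaces iodobenzene. This should give 8, where the route is rejoined.

**Step 7.**
- What may go wrong: DDQ may act as a carbon or oxygen electrophile towards the dienol ether instead of as a hydride acceptor; adventitious acid may hydrolyse the silyl dienol ether back to 8; the electron-rich product may be over-oxidised.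
- Fallback: stepwise α-functionalisation and elimination, setting out from 9. PhSeCl in THF at −78 °C should selenenylate the CH terminus of the dienol ether and give 2-[(tert-butyldimethylsilyl)oxy]-6-oxo-4-pentyl-5-(phenylselanyl)cyclohex-1-en-1-yl 2,4-dimethoxy-6-propylbenzoate F2. Oxidation with H2O2 and pyridine at 0 °C to rt, syn-elimination of the selenoxide and tautomerisation should give 2-[(tert-butyldimethylsilyl)oxy]-6-hydroxy-4-pentylphenyl 2,4-dimethoxy-6-propylbenzoate F3. TBAF and AcOH then give 11, where the route is rejoined.

**Step 9.**
- What may go wrong: competing formylation of ring A at C5'; a second formylation of ring B; Lewis-acid demethylation of the methoxy ortho to the ester; acyl migration to a neighbouring phenol oxygen.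
- Fallback: setting out from 11, Casnati–Skattebøl ortho-formylation with MgCl2, Et3N and paraformaldehyde in THF at reflux. It proceeds through a magnesium phenoxide–formaldehyde complex and can react only ortho to a free phenol, so ring A is excluded by mechanism. It returns to the route at 13, and no compound outside the list is made (F0).

**Step 10.**
- What may go wrong: chlorination of the free C5 position of ring B by hypochlorous acid or chlorine dioxide that escapes the scavenger; decarboxylation of the product during acidic work-up.
- Fallback: setting out from 11 and bypassing 13, direct ortho-carboxylation of the resorcinol with MeOMgOCO2Me (Stiles reagent) in DMF at about 120 °C, then cold acidic work-up. It returns at 14, and no compound outside the list is made (F0). The hindered ester must survive the basic magnesium reagent, which is the weak point of this fallback.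

## Further compounds

F1 | step 5 | phenyliodonium 2,6-dioxo-4-pentylcyclohexan-1-ide | CCCCCC1CC(=O)[C-]([I+]c2ccccc2)C(=O)C1
F2 | step 7 | 2-[(tert-butyldimethylsilyl)oxy]-6-oxo-4-pentyl-5-(phenylselanyl)cyclohex-1-en-1-yl 2,4-dimethoxy-6-propylbenzoate (racemic, relative configuration not defined) | CCCCCC1CC(O[Si](C)(C)C(C)(C)C)=C(OC(=O)c2c(CCC)cc(OC)cc2OC)C(=O)C1[Se]c1ccccc1
F3 | step 7 | 2-[(tert-butyldimethylsilyl)oxy]-6-hydroxy-4-pentylphenyl 2,4-dimethoxy-6-propylbenzoate | CCCCCc1cc(O)c(OC(=O)c2c(CCC)cc(OC)cc2OC)c(O[Si](C)(C)C(C)(C)C)c1
F0 | step 9 | none | none
F0 | step 10 | none | none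
A1 | alternative 1 | benzyl 2,4-bis(benzyloxy)-3-[(2,4-dihydroxy-6-propylbenzoyl)oxy]-6-pentylbenzoate | CCCCCc1cc(OCc2ccccc2)c(OC(=O)c2c(CCC)cc(O)cc2O)c(OCc2ccccc2)c1C(=O)OCc1ccccc1
A2 | alternative 1 | benzyl 2,4-bis(benzyloxy)-6-pentyl-3-[(3,5,7-trioxodecanoyl)oxy]benzoate | CCCCCc1cc(OCc2ccccc2)c(OC(=O)CC(=O)CC(=O)CC(=O)CCC)c(OCc2ccccc2)c1C(=O)OCc1ccccc1
A3 | alternative 1 | benzyl 2,4-bis(benzyloxy)-3-hydroxy-6-pentylbenzoate | CCCCCc1cc(OCc2ccccc2)c(O)c(OCc2ccccc2)c1C(=O)OCc1ccccc1
A4 | alternative 2 | 3-formyl-2,6-dihydroxy-4-pentylphenyl 2,4-dimethoxy-6-propylbenzoate (same structure as 13) | CCCCCc1cc(O)c(OC(=O)c2c(CCC)cc(OC)cc2OC)c(O)c1C=O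
A5 | alternative 2 | 2,6-dihydroxy-4-pentylphenyl 2,4-dimethoxy-6-propylbenzoate (same structure as 11) | CCCCCc1cc(O)c(OC(=O)c2c(CCC)cc(OC)cc2OC)c(O)c1
A6 | alternative 2 | 5-pentylbenzene-1,2,3-triol | CCCCCc1cc(O)c(O)c(O)c1
A7 | alternative 3 | benzyl 2,4-bis(benzyloxy)-3-[(4-hydroxy-2-methoxy-6-propylbenzoyl)oxy]-6-pentylbenzoate | CCCCCc1cc(OCc2ccccc2)c(OC(=O)c2c(CCC)cc(O)cc2OC)c(OCc2ccccc2)c1C(=O)OCc1ccccc1
A8 | alternative 3 | benzyl 2,4-bis(benzyloxy)-3-(hex-2-ynoyloxy)-6-pentylbenzoate | CCCCCc1cc(OCc2ccccc2)c(OC(=O)C#CCCC)c(OCc2ccccc2)c1C(=O)OCc1ccccc1
A9 | alternative 3 | 1,1-dimethoxy-3-(trimethylsilyloxy)buta-1,3-diene | COC(OC)=CC(=C)O[Si](C)(C)C
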